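**Strategy**

The saturated ring of the tetralin is disconnected at C3–C4. C4 is its only non-stereogenic sp3 carbon and is benzylic to the fused dimethoxybenzene ring, so a nitrogen atom placed between C4 and C3 gives a 2-benzazepine from which nitrogen can be excised through an isodiazene. This one operation contracts the seven-membered azacycle to the six-membered carbocycle with C1, C2 and C3 already in place. The benzazepine comes from a Pictet–Spengler closure of an acyclic amine in which the future C1 carries two identical 3,4-dimethoxyphenyl groups: the pendant aryl and the fused ring are the same unit, and C1 becomes stereogenic only on annulation.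

Key step: step 6

Remark: the SMILES is read as (1R,2R,3R)-1-(3,4-dimethoxyphenyl)-6,7-dimethoxy-2,3-dimethyl-1,2,3,4-tetrahydronaphthalene, with the aryl group at C1 trans to the C2 methyl and the C2 and C3 methyls cis. Tetralin numbering is used for the target and 2-benzazepine numbering for compound 14.

**Route**

Step 1
Reactants: 1 (S)-2-methylpropane-2-sulfinamide; 2 acetaldehyde
Product: 3 (S,E)-N-ethylidene-2-methylpropane-2-sulfinamide
Conditions: acetaldehyde (3 equiv), anhydrous CuSO4 (2 equiv), CH2Cl2, 0 °C to rt
Reagents that add atoms: acetaldehyde, CC=O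
Why: Condensation of a sulfinamide with an aldehyde (N-sulfinyl imine formation), driven by the desiccant, should give the E-aldimine without touching the sulfur stereocenter, which then directs both carbon stereocenters of the chain.

Step 2
Reactants: 3 (S,E)-N-ethylidene-2-methylpropane-2-sulfinamide; 4 methyl propanoate
Product: 7 methyl (2R,3S)-3-{[(S)-tert-butylsulfinyl]amino}-2-methylbutanoate, via lithium enolate 5 (not isolated), via titanium enolate 6 (not isolated)
Conditions: 4, LDA (commercial solution), THF, −78 °C; ClTi(OiPr)3 (2 equiv), −78 °C; then 3, −78 °C; aq NH4Cl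
Reagents that add atoms: methyl propanoate, CCC(=O)OC
Why: Mannich addition of a titanium ester enolate to an N-sulfinyl aldimine through a closed chair transition state in which titanium is held by the imine nitrogen and the sulfinyl oxygen: the (S)-sulfinyl group should direct attack so that the amine carbon becomes 3S, and the enolate with methyl trans to the O–metal bond, meeting the axial imine methyl, should give the syn (2R) methyl.

Step 3
Reactants: 7 methyl (2R,3S)-3-{[(S)-tert-butylsulfinyl]amino}-2-methylbutanoate; 8 (3,4-dimethoxyphenyl)magnesium bromide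
Product: 9 (S)-N-[(2S,3R)-4,4-bis(3,4-dimethoxyphenyl)-4-hydroxy-3-methylbutan-2-yl]-2-methylpropane-2-sulfinamide
Conditions: 8 (4 equiv, 0.5 M in THF), THF, 0 °C to rt; H2O/aq NH4Cl
Reagents that add atoms: (3,4-dimethoxyphenyl)magnesium bromide, COc1ccc([Mg]Br)cc1OC
Why: Double Grignard addition to the ester (one further equivalent is consumed by the sulfinamide N–H) should outpace enolisation and give the tertiary diaryl carbinol, whose carbinol carbon is not stereogenic because both aryl groups are the same.

Step 4
Reactants: 9 (S)-N-[(2S,3R)-4,4-bis(3,4-dimethoxyphenyl)-4-hydroxy-3-methylbutan-2-yl]-2-methylpropane-2-sulfinamide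
Product: 11 (2S,3S)-4,4-bis(3,4-dimethoxyphenyl)-3-methylbutan-2-amine, via deoxygenated sulfinamide 10 (not isolated)
Conditions: Et3SiH (5 equiv), TFA (10 equiv), CH2Cl2, 0 °C; concentrate; HCl (4 M in dioxane), MeOH, rt; aq NaOH
Reagents that add atoms: none
Why: Ionic hydrogenation: the carbinol ionises to a bis(3,4-dimethoxyphenyl)carbenium ion that the excess silane should reduce faster than it can lose the neighbouring proton, so the adjacent methyl-bearing stereocenter is kept, and acidic methanolysis then removes the N-sulfinyl group.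

Step 5
Reactants: 11 (2S,3S)-4,4-bis(3,4-dimethoxyphenyl)-3-methylbutan-2-amine; 12 paraformaldehyde
Product: 14 (3S,4S,5R)-5-(3,4-dimethoxyphenyl)-7,8-dimethoxy-3,4-dimethyl-2,3,4,5-tetrahydro-1H-2-benzazepine, via N-methyleneiminium ion 13 (not isolated)
Conditions: (CH2O)n (1.0 equiv CH2O), MeOH, rt; then TFA, CH2Cl2, 0 to 40 °C; aq NaOH
Reagents that add atoms: formaldehyde (from paraformaldehyde), C=O
Why: Pictet–Spengler reaction: the iminium ion should attack, para to a methoxy group, the one of the two diastereotopic dimethoxyphenyl rings whose reaction leaves the other aryl group equatorial and anti to the C4 methyl, closing the seven-membered ring (7-endo-trig) and setting C5 as R, trans to that methyl.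

Step 6
Reactants: 14 (3S,4S,5R)-5-(3,4-dimethoxyphenyl)-7,8-dimethoxy-3,4-dimethyl-2,3,4,5-tetrahydro-1H-2-benzazepine; 15 N-(benzyloxy)-N-(pivaloyloxy)-4-(trifluoromethyl)benzamide
Product: 18 (1R,2R,3R)-1-(3,4-dimethoxyphenyl)-6,7-dimethoxy-2,3-dimethyl-1,2,3,4-tetrahydronaphthalene, via N-aminated adduct 16 (not isolated), via isodiazene 17 (not isolated)
Conditions: 15 (1.5 equiv), THF, 45 °C
Reagents that add atoms: none
Why: The secondary amine displaces pivalate at the nitrogen of the anomeric amide to give adduct 16, whose benzyloxy group migrates to the acyl carbon and releases benzyl 4-(trifluoromethyl)benzoate and the isodiazene 17; 17 breaks its benzylic C1–N bond, loses N2 and leaves a singlet diradical (benzylic CH2 radical and secondary radical at C3 of the azepine) that collapses to the C3–C4 bond of the tetralin. The closest known reaction type is the nitrogen deletion of secondary benzylic amines through isodiazenes, which is known to contract cyclic benzylic amines by one atom. The six-membered ring closes by intramolecular radical–radical recombination of this 1,6-diradical, the two termini being the former neighbours of nitrogen. No new stereocenter is created: C1 and C2 of the tetralin are not touched, and C3 must be re-formed with retention, which is controlled by the tethered benzylic radical lying on the face that nitrogen occupied (least-motion collapse of the geminate pair before rotation about C2–C3). The step needs recombination to outrun rotation at C3, disproportionation of the diradical and isomerisation of 17 to a hydrazone; the rigid o-phenylene tether, the singlet state of the pair and the weak benzylic C–N bond should secure this, although some C3 epimer, a separable diastereomer, is the expected by-product.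

**Compound list**

1 | (S)-2-methylpropane-2-sulfinamide | CC(C)(C)[S@](=O)N | starting material
2 | acetaldehyde | CC=O | starting material
3 | (S,E)-N-ethylidene-2-methylpropane-2-sulfinamide | CC(C)(C)[S@](=O)/N=C/C | intermediate
4 | methyl propanoate | CCC(=O)OC | starting material
5 | lithium enolate of methyl propanoate (methyl trans to OLi) | C/C=C(\OC)O[Li] | intermediate
6 | triisopropoxytitanium enolate of methyl propanoate (methyl trans to OTi) | C/C=C(\OC)O[Ti](OC(C)C)(OC(C)C)OC(C)C | intermediate
7 | methyl (2R,3S)-3-{[(S)-tert-butylsulfinyl]amino}-2-methylbutanoate | COC(=O)[C@H](C)[C@H](C)N[S@@](=O)C(C)(C)C | intermediate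
8 | (3,4-dimethoxyphenyl)magnesium bromide | COc1ccc([Mg]Br)cc1OC | starting material
9 | (S)-N-[(2S,3R)-4,4-bis(3,4-dimethoxyphenyl)-4-hydroxy-3-methylbutan-2-yl]-2-methylpropane-2-sulfinamide | COc1ccc(C(O)(c2ccc(OC)c(OC)c2)[C@H](C)[C@H](C)N[S@@](=O)C(C)(C)C)cc1OC | intermediate
10 | (S)-N-[(2S,3S)-4,4-bis(3,4-dimethoxyphenyl)-3-methylbutan-2-yl]-2-methylpropane-2-sulfinamide | COc1ccc(C(c2ccc(OC)c(OC)c2)[C@H](C)[C@H](C)N[S@@](=O)C(C)(C)C)cc1OC | intermediate
11 | (2S,3S)-4,4-bis(3,4-dimethoxyphenyl)-3-methylbutan-2-amine | COc1ccc(C(c2ccc(OC)c(OC)c2)[C@H](C)[C@H](C)N)cc1OC | intermediate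
12 | paraformaldehyde (formaldehyde source) | C=O | starting material
13 | N-methyleneiminium ion of 11 | COc1ccc(C(c2ccc(OC)c(OC)c2)[C@H](C)[C@H](C)[NH+]=C)cc1OC | intermediate
14 | (3S,4S,5R)-5-(3,4-dimethoxyphenyl)-7,8-dimethoxy-3,4-dimethyl-2,3,4,5-tetrahydro-1H-2-benzazepine | COc1ccc([C@@H]2c3cc(OC)c(OC)cc3CN[C@@H](C)[C@H]2C)cc1OC | intermediate
15 | N-(benzyloxy)-N-(pivaloyloxy)-4-(trifluoromethyl)benzamide | CC(C)(C)C(=O)ON(OCc1ccccc1)C(=O)c1ccc(cc1)C(F)(F)F | starting material
16 | N-(benzyloxy)-N-[benzazepin-2-yl of 14]-4-(trifluoromethyl)benzamide (N-aminated adduct) | COc1ccc([C@@H]2c3cc(OC)c(OC)cc3CN(N(OCc4ccccc4)C(=O)c4ccc(cc4)C(F)(F)F)[C@@H](C)[C@H]2C)cc1OC | intermediate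
17 | isodiazene (1,1-diazene) of 14 | COc1ccc([C@@H]2c3cc(OC)c(OC)cc3C[N+](=[N-])[C@@H](C)[C@H]2C)cc1OC | intermediate
18 | (1R,2R,3R)-1-(3,4-dimethoxyphenyl)-6,7-dimethoxy-2,3-dimethyl-1,2,3,4-tetrahydronaphthalene | COc1ccc([C@@H]2c3cc(OC)c(OC)cc3C[C@@H](C)[C@H]2C)cc1OC | target

**Step count and risks**

Total step count: 6. Longest linear sequence: 6 steps (1 → 3 → 7 → 9 → 11 → 14 → 18).

Steps most likely to fail:

1. Step 6. The configuration at C3 may erode if the diradical rotates before it recombines, which would give the C3 epimer. The diradical may also disproportionate by hydrogen transfer to a ring-opened alkene, or the isodiazene may isomerise to a hydrazone. Fallback, from 14 back to 18, by an ylide route in which the nitrogen leaves only after the ring has contracted: exhaustive methylation (MeI, K2CO3, MeCN) should give the N,N-dimethylbenzazepinium iodide F1. PhLi in Et2O should form the benzylic ammonium ylide, and a Stevens 1,2-shift of C3 from nitrogen to the ylide carbon (a ring contraction known for benzo-fused azepinium salts, with retention in the migrating carbon) should give the 4-(dimethylamino)tetralin F2. Methylation (MeI) should give the trimethylammonium iodide F3, and hydrogenolysis of its benzylic C–N bond (H2, Pd/C, MeOH; aq K2CO3) should give 18.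

2. Step 4. The methyl-bearing carbon next to the diarylcarbenium ion may epimerise through reversible proton loss to the 1,1-diarylalkene before hydride is delivered. Fallback, from 7 back to 11, replacing the free cation by a surface hydrogenolysis: HCl in MeOH should remove the sulfinyl group to give methyl (2R,3S)-3-amino-2-methylbutanoate hydrochloride F4. Excess 8 should give the amino alcohol (2R,3S)-3-amino-1,1-bis(3,4-dimethoxyphenyl)-2-methylbutan-1-ol F5, and CDI should close the cyclic carbamate (4S,5R)-6,6-bis(3,4-dimethoxyphenyl)-4,5-dimethyl-1,3-oxazinan-2-one F6. H2 over Pd/C in MeOH/AcOH should cleave the dibenzylic C–O bond, and the carbamic acid should lose CO2 to give 11.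

3. Step 5. Closure of the seven-membered ring may be slow, discrimination between the two diastereotopic aryl rings may be incomplete, and a second aminomethylation of the product amine may follow. Fallback, from 11 back to 14, through a stronger acyl-derived electrophile: ethyl formate should give the formamide N-[(2S,3S)-4,4-bis(3,4-dimethoxyphenyl)-3-methylbutan-2-yl]formamide F7. Bischler–Napieralski cyclodehydration (Tf2O, 2-chloropyridine, CH2Cl2) should give the cyclic imine (3S,4S,5R)-5-(3,4-dimethoxyphenyl)-7,8-dimethoxy-3,4-dimethyl-4,5-dihydro-3H-2-benzazepine F8, which NaBH4 in MeOH should reduce to 14; the imine cannot take up a second carbon electrophile.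

Further compounds
F1 | step 6 | (3S,4S,5R)-5-(3,4-dimethoxyphenyl)-7,8-dimethoxy-2,2,3,4-tetramethyl-2,3,4,5-tetrahydro-1H-2-benzazepin-2-ium iodide | COc1ccc([C@@H]2c3cc(OC)c(OC)cc3C[N+](C)(C)[C@@H](C)[C@H]2C)cc1OC.[I-]
F2 | step 6 | (2S,3S,4R)-4-(3,4-dimethoxyphenyl)-6,7-dimethoxy-N,N,2,3-tetramethyl-1,2,3,4-tetrahydronaphthalen-1-amine (both C1 epimers) | COc1ccc([C@@H]2c3cc(OC)c(OC)cc3C(N(C)C)[C@@H](C)[C@H]2C)cc1OC
F3 | step 6 | (2S,3S,4R)-4-(3,4-dimethoxyphenyl)-6,7-dimethoxy-N,N,N,2,3-pentamethyl-1,2,3,4-tetrahydronaphthalen-1-aminium iodide (both C1 epimers) | COc1ccc([C@@H]2c3cc(OC)c(OC)cc3C([N+](C)(C)C)[C@@H](C)[C@H]2C)cc1OC.[I-]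
F4 | step 4 | methyl (2R,3S)-3-amino-2-methylbutanoate hydrochloride | COC(=O)[C@H](C)[C@H](C)N.Cl
F5 | step 4 | (2R,3S)-3-amino-1,1-bis(3,4-dimethoxyphenyl)-2-methylbutan-1-ol | COc1ccc(C(O)(c2ccc(OC)c(OC)c2)[C@H](C)[C@H](C)N)cc1OC
F6 | step 4 | (4S,5R)-6,6-bis(3,4-dimethoxyphenyl)-4,5-dimethyl-1,3-oxazinan-2-one | O=C1N[C@@H](C)[C@@H](C)C(c2ccc(OC)c(OC)c2)(c2ccc(OC)c(OC)c2)O1
F7 | step 5 | N-[(2S,3S)-4,4-bis(3,4-dimethoxyphenyl)-3-methylbutan-2-yl]formamide | COc1ccc(C(c2ccc(OC)c(OC)c2)[C@H](C)[C@H](C)NC=O)cc1OC
F8 | step 5 | (3S,4S,5R)-5-(3,4-dimethoxyphenyl)-7,8-dimethoxy-3,4-dimethyl-4,5-dihydro-3H-2-benzazepine | COc1ccc([C@@H]2c3cc(OC)c(OC)cc3C=N[C@@H](C)[C@H]2C)cc1OC
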